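**Retrosynthetic overview**

- The strategy rests on C2 of the dihydropyran ring B (O1, C2, C3, C4, C4a, C8a). C2 carries CH3, O1, the C3–C4 ethylene and a 4-methylpent-3-enyl arm, so C2/C3/C4 map onto the carbinol carbon and vinyl group of (R)-linalool.
- Ring B therefore needs only two bonds to aromatic ring A: C4–C4a (B-alkyl Suzuki coupling at C–Br) and O1–C8a (palladium C–O arylation at C–Cl), both made in one vessel. Ring A is bought; ring B is the only ring formed.
- Side chain: the (Z)-enoate comes from Still–Gennari olefination of an aldehyde. The aldehyde comes from the prenyl end of the linalool arm by E-selective allylic oxidation, bromination, acetate enolate alkylation and partial reduction.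
- Arene: para-bromination and MOM protection of 3-chloro-5-methylphenol; the MOM group is removed last.

Key step: step 3

Assumptions: commercial (R)-(−)-linalool of high enantiomeric purity is used, and the target's enantiomeric purity is that of this starting material. The tertiary hydroxyl of linalool is taken to react with 9-BBN much more slowly than the vinyl group; any O-borinate that forms is cleaved by the aqueous carbonate of the coupling stage.

**Route**

Step 1
Reactants: 1 3-chloro-5-methylphenol
Product: 2 4-bromo-3-chloro-5-methylphenol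
Conditions: NBS, MeCN, 0 °C → rt
Reagents that add atoms: N-bromosuccinimide, O=C1CCC(=O)N1Br
Why: Electrophilic aromatic bromination in which the hydroxyl directs para, so that in a polar solvent the position between chlorine and methyl should be favoured over the two ortho positions, as is usual for 3,5-disubstituted phenols.

Step 2
Reactants: 2 4-bromo-3-chloro-5-methylphenol
Product: 3 2-bromo-1-chloro-5-(methoxymethoxy)-3-methylbenzene
Conditions: NaH, MOMCl, DMF, 0 °C → rt
Reagents that add atoms: chloromethyl methyl ether, COCCl
Why: Williamson-type O-alkylation of the sodium phenoxide gives the MOM ether, which is inert to boranes, palladium/base, enolates and hydride and can be removed under mild acid at the end.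

Step 3
Reactants: 3 2-bromo-1-chloro-5-(methoxymethoxy)-3-methylbenzene; 4 (R)-linalool, (3R)-3,7-dimethylocta-1,6-dien-3-ol
Product: 7 (2R)-7-(methoxymethoxy)-2,5-dimethyl-2-(4-methylpent-3-en-1-yl)chromane, via linalool 9-BBN adduct 5 (not isolated), via chloroaryl carbinol 6 (not isolated)
Conditions: (a) 4, 9-BBN dimer, THF, 0 °C → rt; (b) 3, Pd(dppf)Cl2 (5 mol %), Cs2CO3, H2O (5 equiv), THF, 65 °C; (c) THF/H2O distilled off with toluene, then Pd(OAc)2 (5 mol %), t-BuXPhos (10 mol %), Cs2CO3, toluene, 100 °C
Reagents that add atoms: 9-borabicyclo[3.3.1]nonane (9-BBN), B1C2CCCC1CCC2 (its boron cage is carried in 5 only; 7 keeps just the hydrogen delivered to C3)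
Why: 9-BBN adds anti-Markovnikov to the monosubstituted vinyl group of 4 only (the trisubstituted alkene is far slower) and puts boron on the future C4; zerovalent palladium from Pd(dppf)Cl2 then inserts into C–Br of 3, the hydroxide-activated alkylborane transmetalates and reductive elimination forms C4–C4a (B-alkyl Suzuki–Miyaura coupling). After the solvent switch the bulky t-BuXPhos–palladium catalyst inserts into C–Cl of 6, Cs2CO3 delivers the tertiary alkoxide to palladium, and C(aryl)–O reductive elimination out of a seven-membered aryl(alkoxo)palladium chelate forms O1–C8a and closes six-membered ring B (Buchwald–Hartwig-type intramolecular etherification of an aryl halide by a tertiary alcohol). Both bond formations are established reaction types; only their telescoping in one vessel on a bromide flanked by chlorine and methyl is untested, which is why the risk of the route sits here. No stereocenter is made: the carbinol carbon of 4 becomes C2 with none of its four bonds touched, and because it bears no hydrogen, β-hydride elimination from the palladium alkoxide cannot occur. The step needs C–Br to react before C–Cl, which the halogen reactivity order and a first catalyst that does not activate aryl chlorides at 65 °C should secure, with near-equimolar borane limiting a second alkylation. It also needs a dry second stage, secured by azeotropic removal of water before the etherification catalyst is added.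

Step 4
Reactants: 7 (2R)-7-(methoxymethoxy)-2,5-dimethyl-2-(4-methylpent-3-en-1-yl)chromane
Product: 8 (2E)-5-[(2R)-7-(methoxymethoxy)-2,5-dimethylchroman-2-yl]-2-methylpent-2-en-1-ol
Conditions: SeO2 (0.3 equiv), t-BuOOH (2.5 equiv), CH2Cl2, rt
Reagents that add atoms: tert-butyl hydroperoxide, CC(C)(C)OO (net oxygen source); selenium dioxide, O=[Se]=O (catalytic carrier that delivers the oxygen)
Why: Riley-type allylic oxidation (ene reaction, then [2,3]-sigmatropic shift) attacks the E-methyl of the terminal trisubstituted alkene, so the (E)-allylic alcohol is expected, with the benzylic positions and the MOM ether left alone at room temperature.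

Step 5
Reactants: 8 (2E)-5-[(2R)-7-(methoxymethoxy)-2,5-dimethylchroman-2-yl]-2-methylpent-2-en-1-ol
Product: 9 (2R)-2-[(3E)-5-bromo-4-methylpent-3-en-1-yl]-7-(methoxymethoxy)-2,5-dimethylchromane
Conditions: CBr4, PPh3, CH2Cl2, 0 °C
Reagents that add atoms: carbon tetrabromide, BrC(Br)(Br)Br
Why: Appel reaction of a primary allylic alcohol proceeds by SN2 displacement of the oxyphosphonium at CH2 under neutral conditions, which should keep the alkene geometry and the MOM ether intact; the bromide is used at once.

Step 6
Reactants: 9 (2R)-2-[(3E)-5-bromo-4-methylpent-3-en-1-yl]-7-(methoxymethoxy)-2,5-dimethylchromane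
Product: 10 ethyl (4E)-7-[(2R)-7-(methoxymethoxy)-2,5-dimethylchroman-2-yl]-4-methylhept-4-enoate
Conditions: EtOAc, LDA, THF, −78 °C; CuI; then 9, −78 → −30 °C
Reagents that add atoms: ethyl acetate, CCOC(C)=O
Why: Copper-mediated alkylation of the lithium enolate of ethyl acetate with a primary allylic bromide should proceed by direct (α) substitution without allylic transposition, adding the two carbons with the E-alkene retained.

Step 7
Reactants: 10 ethyl (4E)-7-[(2R)-7-(methoxymethoxy)-2,5-dimethylchroman-2-yl]-4-methylhept-4-enoate
Product: 11 (4E)-7-[(2R)-7-(methoxymethoxy)-2,5-dimethylchroman-2-yl]-4-methylhept-4-enal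
Conditions: i-Bu2AlH (1.1 equiv), CH2Cl2, −78 °C; aq. Rochelle salt
Reagents that add atoms: none
Why: Partial reduction of an ester with i-Bu2AlH stops at the aluminium hemiacetal at −78 °C, which releases the aldehyde only on work-up.

Step 8
Reactants: 11 (4E)-7-[(2R)-7-(methoxymethoxy)-2,5-dimethylchroman-2-yl]-4-methylhept-4-enal
Product: 12 methyl (2Z,6E)-9-[(2R)-7-(methoxymethoxy)-2,5-dimethylchroman-2-yl]-2,6-dimethylnona-2,6-dienoate
Conditions: (CF3CH2O)2P(O)CH(CH3)CO2Me, KHMDS, 18-crown-6, THF, −78 °C; then 11
Reagents that add atoms: methyl 2-[bis(2,2,2-trifluoroethoxy)phosphoryl]propanoate, COC(=O)C(C)P(=O)(OCC(F)(F)F)OCC(F)(F)F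
Why: Still–Gennari olefination, in which the electron-poor phosphonate with a crown-ether-separated potassium counter-ion eliminates quickly from the kinetic adduct, should place the ester cis to the chain and so set the (Z)-trisubstituted enoate.

Step 9
Reactants: 12 methyl (2Z,6E)-9-[(2R)-7-(methoxymethoxy)-2,5-dimethylchroman-2-yl]-2,6-dimethylnona-2,6-dienoate
Product: 13 methyl (2Z,6E)-9-[(2R)-7-hydroxy-2,5-dimethylchroman-2-yl]-2,6-dimethylnona-2,6-dienoate (the target)
Conditions: p-TsOH·H2O (0.2 equiv), MeOH, 40 °C
Reagents that add atoms: none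
Why: Acid-catalysed acetal methanolysis removes the aryl MOM ether under conditions mild enough for the trisubstituted alkenes and the tertiary aryl ether of ring B, and methanol as solvent makes any ester exchange degenerate.

**Compound list**

1 | 3-chloro-5-methylphenol | Cc1cc(O)cc(Cl)c1 | starting material
2 | 4-bromo-3-chloro-5-methylphenol | Cc1cc(O)cc(Cl)c1Br | intermediate
3 | 2-bromo-1-chloro-5-(methoxymethoxy)-3-methylbenzene | COCOc1cc(C)c(Br)c(Cl)c1 | intermediate
4 | (R)-linalool, (3R)-3,7-dimethylocta-1,6-dien-3-ol | CC(C)=CCC[C@](O)(C)C=C | starting material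
5 | (3S)-1-(9-borabicyclo[3.3.1]nonan-9-yl)-3,7-dimethyloct-6-en-3-ol (same spatial arrangement as 4; the letter changes only because boron ranks below carbon) | CC(C)=CCC[C@](O)(C)CCB1C2CCCC1CCC2 | intermediate (not isolated)
6 | (3R)-1-[2-chloro-4-(methoxymethoxy)-6-methylphenyl]-3,7-dimethyloct-6-en-3-ol | CC(C)=CCC[C@](O)(C)CCc1c(C)cc(OCOC)cc1Cl | intermediate (not isolated)
7 | (2R)-7-(methoxymethoxy)-2,5-dimethyl-2-(4-methylpent-3-en-1-yl)chromane | CC(C)=CCC[C@]1(C)CCc2c(C)cc(OCOC)cc2O1 | intermediate
8 | (2E)-5-[(2R)-7-(methoxymethoxy)-2,5-dimethylchroman-2-yl]-2-methylpent-2-en-1-ol | OC/C(C)=C/CC[C@]1(C)CCc2c(C)cc(OCOC)cc2O1 | intermediate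
9 | (2R)-2-[(3E)-5-bromo-4-methylpent-3-en-1-yl]-7-(methoxymethoxy)-2,5-dimethylchromane | BrC/C(C)=C/CC[C@]1(C)CCc2c(C)cc(OCOC)cc2O1 | intermediate
10 | ethyl (4E)-7-[(2R)-7-(methoxymethoxy)-2,5-dimethylchroman-2-yl]-4-methylhept-4-enoate | CCOC(=O)CC/C(C)=C/CC[C@]1(C)CCc2c(C)cc(OCOC)cc2O1 | intermediate
11 | (4E)-7-[(2R)-7-(methoxymethoxy)-2,5-dimethylchroman-2-yl]-4-methylhept-4-enal | O=CCC/C(C)=C/CC[C@]1(C)CCc2c(C)cc(OCOC)cc2O1 | intermediate
12 | methyl (2Z,6E)-9-[(2R)-7-(methoxymethoxy)-2,5-dimethylchroman-2-yl]-2,6-dimethylnona-2,6-dienoate | COC(=O)/C(C)=C\CC/C(C)=C/CC[C@]1(C)CCc2c(C)cc(OCOC)cc2O1 | intermediate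
13 | methyl (2Z,6E)-9-[(2R)-7-hydroxy-2,5-dimethylchroman-2-yl]-2,6-dimethylnona-2,6-dienoate | COC(=O)/C(C)=C\CC/C(C)=C/CC[C@]1(C)CCc2c(C)cc(O)cc2O1 | target

**Step count and risks**

Total step count: 9. Longest linear sequence: 9 steps (1 → 13); 4 enters at step 3.

Steps most likely to fail:

1. Step 3. Transmetalation at the doubly ortho-substituted arylpalladium bromide may be slow enough for protodebromination to take over. In the second stage, boron residues and traces of hydroxide may tie up the alkoxide or divert the aryl chloride to hydrodechlorination or hydroxylation instead of ring closure. The fallback separates the two events and uses a more reactive halide pair. It sets out from 4, through its 9-BBN adduct 5, and from purchased 3-bromo-5-methylphenol F1. Para-iodination with N-iodosuccinimide in MeCN should give 3-bromo-4-iodo-5-methylphenol F2, and NaH/MOMCl then gives 1-bromo-2-iodo-5-(methoxymethoxy)-3-methylbenzene F3. B-alkyl Suzuki coupling of 5 at the C–I bond (Pd(dppf)Cl2, aqueous Cs2CO3, THF/DMF, rt), with aqueous work-up and chromatography to remove boron, gives isolated (3R)-1-[2-bromo-4-(methoxymethoxy)-6-methylphenyl]-3,7-dimethyloct-6-en-3-ol F4. In a separate dry flask, the known etherification of an aryl bromide by a tertiary alcohol (Pd(OAc)2, dppf, NaOt-Bu, toluene, 100 °C) closes ring B, and the route is rejoined at 7.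

2. Step 4. The allylic oxidation may stall at partial conversion, run on to the enal, or spread to other allylic and benzylic C–H bonds of the electron-rich chromane. The fallback replaces C–H oxidation by alkene cleavage and olefination and sets out from 7. Lemieux–Johnson cleavage (OsO4 cat., NaIO4, 2,6-lutidine, dioxane/H2O) of the terminal alkene gives 3-[(2S)-7-(methoxymethoxy)-2,5-dimethylchroman-2-yl]propanal F5 (same spatial arrangement at C2; the letter changes because the formyl arm outranks C3). Wittig reaction with ethyl 2-(triphenylphosphoranylidene)propanoate gives ethyl (2E)-5-[(2R)-7-(methoxymethoxy)-2,5-dimethylchroman-2-yl]-2-methylpent-2-enoate F6. Reduction with i-Bu2AlH (2.2 equiv, −78 → 0 °C) returns to the route at 8.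

3. Step 6. The ester enolate may self-condense, attack the allylic bromide at the γ-carbon, or simply eliminate it, and the labile bromide may not survive handling. The fallback uses a soft stabilised nucleophile and sets out from 9. Alkylation with sodium dimethyl malonate (NaH, THF, 0 °C → rt) gives dimethyl 2-[(2E)-5-[(2R)-7-(methoxymethoxy)-2,5-dimethylchroman-2-yl]-2-methylpent-2-en-1-yl]propanedioate F7. Krapcho decarboxylation (LiCl, wet DMSO, 150 °C) gives methyl (4E)-7-[(2R)-7-(methoxymethoxy)-2,5-dimethylchroman-2-yl]-4-methylhept-4-enoate F8. Reduction as in step 7 returns to the route at 11.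

**Further compounds**

F1 | step 3 | 3-bromo-5-methylphenol (purchased) | Cc1cc(O)cc(Br)c1
F2 | step 3 | 3-bromo-4-iodo-5-methylphenol | Cc1cc(O)cc(Br)c1I
F3 | step 3 | 1-bromo-2-iodo-5-(methoxymethoxy)-3-methylbenzene | COCOc1cc(C)c(I)c(Br)c1
F4 | step 3 | (3R)-1-[2-bromo-4-(methoxymethoxy)-6-methylphenyl]-3,7-dimethyloct-6-en-3-ol | CC(C)=CCC[C@](O)(C)CCc1c(C)cc(OCOC)cc1Br
F5 | step 4 | 3-[(2S)-7-(methoxymethoxy)-2,5-dimethylchroman-2-yl]propanal | O=CCC[C@]1(C)CCc2c(C)cc(OCOC)cc2O1
F6 | step 4 | ethyl (2E)-5-[(2R)-7-(methoxymethoxy)-2,5-dimethylchroman-2-yl]-2-methylpent-2-enoate | CCOC(=O)/C(C)=C/CC[C@]1(C)CCc2c(C)cc(OCOC)cc2O1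
F7 | step 6 | dimethyl 2-[(2E)-5-[(2R)-7-(methoxymethoxy)-2,5-dimethylchroman-2-yl]-2-methylpent-2-en-1-yl]propanedioate | COC(=O)C(C/C(C)=C/CC[C@]1(C)CCc2c(C)cc(OCOC)cc2O1)C(=O)OC
F8 | step 6 | methyl (4E)-7-[(2R)-7-(methoxymethoxy)-2,5-dimethylchroman-2-yl]-4-methylhept-4-enoate | COC(=O)CC/C(C)=C/CC[C@]1(C)CCc2c(C)cc(OCOC)cc2O1
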